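The 14-membered carbocycle is disconnected at the C5–C6 single bond (cembrane numbering). This bond is the centre of the 1,5-diene C3=C4–C5–C6–C7=C8, where both carbons are allylic. It is also the bond that prenyl transfer forges between an allylic C1 and an isopentenyl C4. The key step copies this head-to-tail union within one molecule. A phenylsulfonyl-stabilised allyl anion at C6 displaces a dienylic chloride at C5 and closes the ring, with all five alkenes and all three carbinol centres already in place. The precursor is a linear, silyl-protected C20 chloro sulfone. Its sulfone comes from opening a vinyl epoxide made by Sharpless epoxidation, which also fixes C9 and the C7=C8 geometry.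

Key step: step 17

Numbering: the ring is C1–C14. C1 bears the isopropenyl group (C15–C17) and C14 the acetate. Methyls C18, C19 and C20 sit on C4, C8 and C12. "5,6-Secocembra" means this skeleton with the C5–C6 bond missing.

Assumption: the (S)-configured phosphoric acid in step 10 is taken to direct the allenylboronate to the aldehyde face that gives the 14S carbinol, by analogy with aromatic and α,β-unsaturated aldehydes; if the sense is opposite, the equally available (R)-acid is used.

Step 1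
Reactants: 1 (E)-3-methylpent-2-en-4-yn-1-ol
Product: 2 (E)-3-methylpenta-2,4-dien-1-ol
Conditions: H2 (1 atm, one equivalent), Pd/CaCO3 poisoned with Pb(OAc)2, quinoline, Et2O, 0 °C
Reagents that add atoms: none
Why: Lindlar-type semihydrogenation: the poisoned palladium surface reduces the terminal alkyne to the vinyl group and should stop there, leaving the E-trisubstituted alkene untouched.

Step 2
Reactants: 2 (E)-3-methylpenta-2,4-dien-1-ol
Product: 3 [(2S,3S)-3-ethenyl-3-methyloxiran-2-yl]methanol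
Conditions: Ti(OiPr)4 (10 mol %), L-(+)-diisopropyl tartrate (12 mol %), t-BuOOH, 4 Å MS, CH2Cl2, −20 °C
Reagents that add atoms: tert-butyl hydroperoxide, CC(C)(C)OO
Why: Sharpless asymmetric epoxidation: the titanium tartrate complex binds the allylic alcohol and epoxidises only the adjacent C8=C9 alkene, and L-(+)-tartrate should deliver oxygen to the face that gives the 2S,3S epoxide, as with other E-3,3-disubstituted allylic alcohols, which sets C9.

Step 3
Reactants: 3 [(2S,3S)-3-ethenyl-3-methyloxiran-2-yl]methanol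
Product: 4 (2R,3E)-3-methyl-5-(phenylsulfonyl)pent-3-ene-1,2-diol
Conditions: PhSO2Na, AcOH (1 equiv), Pd(PPh3)4 (3 mol %), THF, 0 °C → rt
Reagents that add atoms: sodium benzenesulfinate, [Na+].[O-]S(=O)c1ccccc1
Why: Tsuji–Trost-type opening of a vinyl epoxide: zerovalent palladium ionises the strained allylic C8–O bond, the soft sulfinate adds reversibly to the unhindered terminus C6 so that the linear E-allyl sulfone should result, and the C9–O bond is never broken, so C9 is retained.

Step 4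
Reactants: 4 (2R,3E)-3-methyl-5-(phenylsulfonyl)pent-3-ene-1,2-diol
Product: 5 (2R,3E)-1,2-bis(tert-butyldimethylsilyloxy)-3-methyl-5-(phenylsulfonyl)pent-3-ene
Conditions: TBSCl, imidazole, DMF, rt
Reagents that add atoms: tert-butyldimethylsilyl chloride, CC(C)(C)[Si](C)(C)Cl
Why: Standard silylation with silyl chloride and imidazole covers both hydroxyl groups without touching C9 or the sulfone.

Step 5
Reactants: 5 (2R,3E)-1,2-bis(tert-butyldimethylsilyloxy)-3-methyl-5-(phenylsulfonyl)pent-3-ene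
Product: 6 (2R,3E)-2-(tert-butyldimethylsilyloxy)-3-methyl-5-(phenylsulfonyl)pent-3-en-1-ol
Conditions: HF·pyridine, pyridine, THF, 0 °C
Reagents that add atoms: none
Why: Chemoselective desilylation: buffered HF cleaves the unhindered primary silyl ether much faster than the secondary allylic one next to the branched alkene.

Step 6
Reactants: 6 (2R,3E)-2-(tert-butyldimethylsilyloxy)-3-methyl-5-(phenylsulfonyl)pent-3-en-1-ol
Product: 7 (2R,3E)-2-(tert-butyldimethylsilyloxy)-3-methyl-5-(phenylsulfonyl)pent-3-enal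
Conditions: Dess–Martin periodinane, NaHCO3, CH2Cl2, 0 °C; used at once
Reagents that add atoms: none
Why: Dess–Martin oxidation under buffered, non-basic conditions should give the α-silyloxy β,γ-unsaturated aldehyde without epimerisation at C9 or migration of the alkene.

Step 7
Reactants: 8 prop-2-yn-1-ol, 9 isopropenylmagnesium bromide
Product: 11 (2Z)-3-iodo-2-(prop-1-en-2-yl)prop-2-en-1-ol, via cyclic alkenylmagnesium alkoxide 10 (not isolated)
Conditions: 9 (2.5 equiv), CuI (10 mol %), THF, −10 °C → rt; I2, −78 → 0 °C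
Reagents that add atoms: iodine, II
Why: Copper-catalysed anti-carbomagnesiation of a propargylic alkoxide: the isopropenyl group adds to the inner alkyne carbon (C1) and magnesium ends on C2 cis to the CH2O group in a five-membered chelate, so iodinolysis with retention fixes the 1Z geometry.

Step 8
Reactants: 12 tert-butyldimethyl(prop-2-yn-1-yloxy)silane, 11 (2Z)-3-iodo-2-(prop-1-en-2-yl)prop-2-en-1-ol
Product: 14 (2Z,4E)-6-(tert-butyldimethylsilyloxy)-5-methyl-2-(prop-1-en-2-yl)hexa-2,4-dien-1-ol, via alkenylalane 13 (not isolated)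
Conditions: 12, Me3Al, Cp2ZrCl2 (20 mol %), CH2Cl2, 0 °C → rt, excess Me3Al removed in vacuo; 11 (pre-treated with 1 equiv Me3Al), ZnCl2 (cat.), Pd(PPh3)4 (5 mol %), THF, rt
Reagents that add atoms: trimethylaluminium, C[Al](C)C
Why: Negishi zirconium-catalysed carboalumination (syn-addition of Me–Al, methyl C18 on C4) followed by palladium-catalysed Negishi-type alkenyl–alkenyl cross-coupling, both stereoretentive, should give the 1Z,3E diene next to the isopropenyl group.

Step 9
Reactants: 14 (2Z,4E)-6-(tert-butyldimethylsilyloxy)-5-methyl-2-(prop-1-en-2-yl)hexa-2,4-dien-1-ol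
Product: 15 (2Z,4E)-6-(tert-butyldimethylsilyloxy)-5-methyl-2-(prop-1-en-2-yl)hexa-2,4-dienal
Conditions: activated MnO2, CH2Cl2, rt, dark
Reagents that add atoms: none
Why: Allylic oxidation with MnO2 is selective for the allylic alcohol and neutral enough to keep the Z-enal geometry and the silyl ether.

Step 10
Reactants: 15 (2Z,4E)-6-(tert-butyldimethylsilyloxy)-5-methyl-2-(prop-1-en-2-yl)hexa-2,4-dienal, 16 allenylboronic acid pinacol ester
Product: 18 (4S,5Z,7E)-9-(tert-butyldimethylsilyloxy)-8-methyl-5-(prop-1-en-2-yl)nona-5,7-dien-1-yn-4-ol, via O-boryl ether 17 (not isolated)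
Conditions: (S)-3,3′-bis(2,4,6-triisopropylphenyl)-1,1′-binaphthyl-2,2′-diyl hydrogen phosphate (10 mol %), 4 Å MS, toluene, −20 °C; aqueous work-up
Reagents that add atoms: none
Why: Chiral phosphoric acid catalysed propargylation with an allenylboronate: the acid activates the boronate in a closed six-membered SE2′ transition state that can give only the homopropargylic alcohol, and the catalyst selects the aldehyde face, which sets C14 as S.

Step 11
Reactants: 18 (4S,5Z,7E)-9-(tert-butyldimethylsilyloxy)-8-methyl-5-(prop-1-en-2-yl)nona-5,7-dien-1-yn-4-ol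
Product: 19 (4S,5Z,7E)-4,9-bis(tert-butyldimethylsilyloxy)-8-methyl-5-(prop-1-en-2-yl)nona-5,7-dien-1-yne
Conditions: TBSOTf, 2,6-lutidine, CH2Cl2, −78 → 0 °C
Reagents that add atoms: tert-butyldimethylsilyl triflate, CC(C)(C)[Si](C)(C)OS(=O)(=O)C(F)(F)F
Why: Silylation with the reactive silyl triflate covers the hindered C14 carbinol under non-ionising, weakly basic conditions, so C14 is not scrambled.

Step 12
Reactants: 19 (4S,5Z,7E)-4,9-bis(tert-butyldimethylsilyloxy)-8-methyl-5-(prop-1-en-2-yl)nona-5,7-dien-1-yne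
Product: 21 (1E,4S,5Z,7E)-4,9-bis(tert-butyldimethylsilyloxy)-1-iodo-2,8-dimethyl-5-(prop-1-en-2-yl)nona-1,5,7-triene, via alkenylalane 20 (not isolated)
Conditions: Me3Al, Cp2ZrCl2 (25 mol %), CH2Cl2, 0 °C → rt; I2, THF, −30 °C
Reagents that add atoms: trimethylaluminium, C[Al](C)C; iodine, II
Why: Negishi carboalumination adds Me–Al syn across the terminal alkyne only (methyl C20 on C12, aluminium on C11, the di- and trisubstituted alkenes being inert), and iodinolysis with retention gives the E-iodide that carries the 11E geometry.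

Step 13
Reactants: 21 (1E,4S,5Z,7E)-4,9-bis(tert-butyldimethylsilyloxy)-1-iodo-2,8-dimethyl-5-(prop-1-en-2-yl)nona-1,5,7-triene, 7 (2R,3E)-2-(tert-butyldimethylsilyloxy)-3-methyl-5-(phenylsulfonyl)pent-3-enal
Product: 24 (9R,10R,14S)-10-hydroxy-6-(phenylsulfonyl)-5,9,14-tris(tert-butyldimethylsilyloxy)-5,6-secocembra-1Z,3E,7E,11E,15-pentaene, via alkenyllithium 22 (not isolated), via alkenyl(ethyl)zinc 23 (not isolated)
Conditions: 21, t-BuLi (2 equiv), Et2O, −78 °C; EtZnCl (1 equiv), −78 → 0 °C, solvent changed to toluene; EtZnCl (1.5 equiv), 7, −30 → 0 °C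
Reagents that add atoms: tert-butyllithium, [Li]C(C)(C)C (Li of 22 only); ethylzinc chloride, CC[Zn]Cl (EtZn of 23 only)
Why: Chelation-controlled 1,2-addition of a vinylzinc reagent to an α-silyloxy aldehyde (Cram chelate model): the alkylzinc halide ties the C10 carbonyl and the C9 silyloxy oxygen into a five-membered chelate so that attack past the C9–H should give the 9,10-syn (10R) alcohol, and the non-basic zinc reagent leaves the acidic C6–H of the sulfone alone.

Step 14
Reactants: 24 (9R,10R,14S)-10-hydroxy-6-(phenylsulfonyl)-5,9,14-tris(tert-butyldimethylsilyloxy)-5,6-secocembra-1Z,3E,7E,11E,15-pentaene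
Product: 25 (9R,10R,14S)-6-(phenylsulfonyl)-5,9,10,14-tetrakis(tert-butyldimethylsilyloxy)-5,6-secocembra-1Z,3E,7E,11E,15-pentaene
Conditions: TBSOTf, 2,6-lutidine, CH2Cl2, −78 → 0 °C
Reagents that add atoms: tert-butyldimethylsilyl triflate, CC(C)(C)[Si](C)(C)OS(=O)(=O)C(F)(F)F
Why: Silylation with silyl triflate masks the bis-allylic C10 carbinol, which would otherwise compete as an alkoxide nucleophile in the ring closure.

Step 15
Reactants: 25 (9R,10R,14S)-6-(phenylsulfonyl)-5,9,10,14-tetrakis(tert-butyldimethylsilyloxy)-5,6-secocembra-1Z,3E,7E,11E,15-pentaene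
Product: 26 (9R,10R,14S)-5-hydroxy-6-(phenylsulfonyl)-9,10,14-tris(tert-butyldimethylsilyloxy)-5,6-secocembra-1Z,3E,7E,11E,15-pentaene
Conditions: HF·pyridine, pyridine, THF, 0 °C
Reagents that add atoms: none
Why: Chemoselective desilylation: only the C5 ether is primary and unhindered, so it should be cleaved well before the three congested secondary silyl ethers.

Step 16
Reactants: 26 (9R,10R,14S)-5-hydroxy-6-(phenylsulfonyl)-9,10,14-tris(tert-butyldimethylsilyloxy)-5,6-secocembra-1Z,3E,7E,11E,15-pentaene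
Product: 27 (9R,10R,14S)-5-chloro-6-(phenylsulfonyl)-9,10,14-tris(tert-butyldimethylsilyloxy)-5,6-secocembra-1Z,3E,7E,11E,15-pentaene
Conditions: NCS, Me2S, CH2Cl2, −20 → 0 °C
Reagents that add atoms: N-chlorosuccinimide, O=C1CCC(=O)N1Cl
Why: Corey–Kim allylic chlorination converts the primary dienylic alcohol through its alkoxysulfonium salt by direct SN2 displacement under neutral conditions, without allylic transposition or loss of the 3E geometry.

Step 17
Reactants: 27 (9R,10R,14S)-5-chloro-6-(phenylsulfonyl)-9,10,14-tris(tert-butyldimethylsilyloxy)-5,6-secocembra-1Z,3E,7E,11E,15-pentaene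
Product: 29 (9R,10R,14S)-6-(phenylsulfonyl)-9,10,14-tris(tert-butyldimethylsilyloxy)cembra-1Z,3E,7E,11E,15-pentaene (C6 epimers), via potassium sulfonyl carbanion 28 (not isolated)
Conditions: KN(SiMe3)2 (1.5 equiv), THF, slow addition of 27 by syringe pump (final about 1 mM), −78 → 0 °C
Reagents that add atoms: potassium bis(trimethylsilyl)amide, C[Si](C)(C)[N-][Si](C)(C)C.[K+] (K of 28 only)
Why: KN(SiMe3)2 removes a C6–H of the allylic sulfone, and the α-sulfonyl allyl anion displaces chloride from the primary dienylic carbon C5 in an intramolecular SN2 reaction, which forms the C5–C6 bond. The closest known reaction type is the allylic sulfone–allylic halide head-to-tail coupling of polyprenoid synthesis (Julia-type sulfone alkylation) in its intramolecular, macrocycle-forming version, and it mirrors prenyl transfer with inverted polarity. The one ring closed is the 14-membered carbocycle, in a 14-exo-tet mode. The only new stereocentre, C6, is not controlled and need not be, because step 18 erases it, while C9, C10 and C14 lie outside the reacting centres and are not touched. The step needs α- over γ-alkylation (the sulfone localises the charge at C6 and C8 is fully substituted), SN2 over SN2′ (C5 is primary and open, C3 and C1 are not) and ring closure over oligomerisation (slow addition at high dilution). Neither alkene is ionised or metallated, so the 3E and 7E geometries persist, and the silyloxide at C9 is too poor a leaving group for vinylogous elimination at low temperature.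

Step 18
Reactants: 29 (9R,10R,14S)-6-(phenylsulfonyl)-9,10,14-tris(tert-butyldimethylsilyloxy)cembra-1Z,3E,7E,11E,15-pentaene
Product: 30 (9R,10R,14S)-9,10,14-tris(tert-butyldimethylsilyloxy)cembra-1Z,3E,7E,11E,15-pentaene
Conditions: PdCl2(dppp) (10 mol %), LiHBEt3, THF, 0 °C
Reagents that add atoms: none
Why: Palladium-catalysed hydride desulfonylation of an allylic sulfone: ionisation gives the C6–C7–C8 π-allyl complex and hydride goes to the less substituted terminus C6, a process known to keep the position and E geometry of prenyl-type trisubstituted alkenes, while the allylic silyl ethers do not ionise.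

Step 19
Reactants: 30 (9R,10R,14S)-9,10,14-tris(tert-butyldimethylsilyloxy)cembra-1Z,3E,7E,11E,15-pentaene
Product: 31 (9R,10R,14S)-cembra-1Z,3E,7E,11E,15-pentaene-9,10,14-triol
Conditions: Bu4NF, THF, rt → 40 °C
Reagents that add atoms: none
Why: Fluoride-induced global desilylation cleaves only Si–O bonds, so all three carbinol configurations and the acid-sensitive triene are preserved.

Step 20
Reactants: 31 (9R,10R,14S)-cembra-1Z,3E,7E,11E,15-pentaene-9,10,14-triol
Product: 34 (1Z,3E,7E,11E,9R,10R,14S)-14-acetoxycembra-1,3,7,11,15-pentaene-9,10-diol (CNP0330994.1), via phenylboronate 32 (not isolated), via phenylboronate acetate 33 (not isolated)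
Conditions: PhB(OH)2, 4 Å MS, CH2Cl2, rt; Ac2O, pyridine, DMAP (cat.), 0 °C → rt; pinacol, rt
Reagents that add atoms: acetic anhydride, CC(=O)OC(C)=O; phenylboronic acid, OB(O)c1ccccc1 (PhB of 32 and 33 only)
Why: Transient boronate protection: the 9,10-syn-diol condenses with phenylboronic acid to a five-membered dioxaborolane, only the C14 hydroxyl is left for DMAP-catalysed acetylation, and transesterification with pinacol frees the diol without touching the acetate or any stereocentre.

Compound list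
1 | (E)-3-methylpent-2-en-4-yn-1-ol | C#C/C(C)=C/CO | starting material
2 | (E)-3-methylpenta-2,4-dien-1-ol | C=C/C(C)=C/CO | intermediate
3 | [(2S,3S)-3-ethenyl-3-methyloxiran-2-yl]methanol | OC[C@@H]1O[C@@]1(C)C=C | intermediate
4 | (2R,3E)-3-methyl-5-(phenylsulfonyl)pent-3-ene-1,2-diol | OC[C@H](O)/C(C)=C/CS(=O)(=O)c1ccccc1 | intermediate
5 | (2R,3E)-1,2-bis(tert-butyldimethylsilyloxy)-3-methyl-5-(phenylsulfonyl)pent-3-ene | CC(C)(C)[Si](C)(C)OC[C@H](O[Si](C)(C)C(C)(C)C)/C(C)=C/CS(=O)(=O)c1ccccc1 | intermediate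
6 | (2R,3E)-2-(tert-butyldimethylsilyloxy)-3-methyl-5-(phenylsulfonyl)pent-3-en-1-ol | OC[C@H](O[Si](C)(C)C(C)(C)C)/C(C)=C/CS(=O)(=O)c1ccccc1 | intermediate
7 | (2R,3E)-2-(tert-butyldimethylsilyloxy)-3-methyl-5-(phenylsulfonyl)pent-3-enal | O=C[C@H](O[Si](C)(C)C(C)(C)C)/C(C)=C/CS(=O)(=O)c1ccccc1 | intermediate
8 | prop-2-yn-1-ol | C#CCO | starting material
9 | isopropenylmagnesium bromide | C=C(C)[Mg]Br | starting material
10 | cyclic alkenylmagnesium alkoxide (Mg bridges C2 and the C14 oxygen) | C=C(C)C1=C[Mg]OC1 | intermediate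
11 | (2Z)-3-iodo-2-(prop-1-en-2-yl)prop-2-en-1-ol | OC/C(=C\I)C(C)=C | intermediate
12 | tert-butyldimethyl(prop-2-yn-1-yloxy)silane | C#CCO[Si](C)(C)C(C)(C)C | starting material
13 | (E)-[3-(tert-butyldimethylsilyloxy)-2-methylprop-1-en-1-yl]dimethylalane | C[Al](C)/C=C(\C)CO[Si](C)(C)C(C)(C)C | intermediate
14 | (2Z,4E)-6-(tert-butyldimethylsilyloxy)-5-methyl-2-(prop-1-en-2-yl)hexa-2,4-dien-1-ol | OC/C(=C\C=C(/C)CO[Si](C)(C)C(C)(C)C)C(C)=C | intermediate
15 | (2Z,4E)-6-(tert-butyldimethylsilyloxy)-5-methyl-2-(prop-1-en-2-yl)hexa-2,4-dienal | O=C/C(=C\C=C(/C)CO[Si](C)(C)C(C)(C)C)C(C)=C | intermediate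
16 | allenylboronic acid pinacol ester | C=C=CB1OC(C)(C)C(C)(C)O1 | starting material
17 | O-(pinacolatoboryl) ether of 18 | C#CC[C@H](OB1OC(C)(C)C(C)(C)O1)/C(=C\C=C(/C)CO[Si](C)(C)C(C)(C)C)C(C)=C | intermediate
18 | (4S,5Z,7E)-9-(tert-butyldimethylsilyloxy)-8-methyl-5-(prop-1-en-2-yl)nona-5,7-dien-1-yn-4-ol | C#CC[C@H](O)/C(=C\C=C(/C)CO[Si](C)(C)C(C)(C)C)C(C)=C | intermediate
19 | (4S,5Z,7E)-4,9-bis(tert-butyldimethylsilyloxy)-8-methyl-5-(prop-1-en-2-yl)nona-5,7-dien-1-yne | C#CC[C@H](O[Si](C)(C)C(C)(C)C)/C(=C\C=C(/C)CO[Si](C)(C)C(C)(C)C)C(C)=C | intermediate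
20 | (1E)-alkenyl(dimethyl)alane from 19 (AlMe2 on C11, methyl on C12) | C[Al](C)/C=C(\C)C[C@H](O[Si](C)(C)C(C)(C)C)/C(=C\C=C(/C)CO[Si](C)(C)C(C)(C)C)C(C)=C | intermediate
21 | (1E,4S,5Z,7E)-4,9-bis(tert-butyldimethylsilyloxy)-1-iodo-2,8-dimethyl-5-(prop-1-en-2-yl)nona-1,5,7-triene | I/C=C(\C)C[C@H](O[Si](C)(C)C(C)(C)C)/C(=C\C=C(/C)CO[Si](C)(C)C(C)(C)C)C(C)=C | intermediate
22 | alkenyllithium from 21 (Li on C11) | [Li]/C=C(\C)C[C@H](O[Si](C)(C)C(C)(C)C)/C(=C\C=C(/C)CO[Si](C)(C)C(C)(C)C)C(C)=C | intermediate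
23 | alkenyl(ethyl)zinc from 22 (ZnEt on C11) | CC[Zn]/C=C(\C)C[C@H](O[Si](C)(C)C(C)(C)C)/C(=C\C=C(/C)CO[Si](C)(C)C(C)(C)C)C(C)=C | intermediate
24 | (9R,10R,14S)-10-hydroxy-6-(phenylsulfonyl)-5,9,14-tris(tert-butyldimethylsilyloxy)-5,6-secocembra-1Z,3E,7E,11E,15-pentaene | O=S(=O)(c1ccccc1)C/C=C(\C)[C@@H](O[Si](C)(C)C(C)(C)C)[C@H](O)/C=C(\C)C[C@H](O[Si](C)(C)C(C)(C)C)/C(=C\C=C(/C)CO[Si](C)(C)C(C)(C)C)C(C)=C | intermediate
25 | (9R,10R,14S)-6-(phenylsulfonyl)-5,9,10,14-tetrakis(tert-butyldimethylsilyloxy)-5,6-secocembra-1Z,3E,7E,11E,15-pentaene | O=S(=O)(c1ccccc1)C/C=C(\C)[C@@H](O[Si](C)(C)C(C)(C)C)[C@H](O[Si](C)(C)C(C)(C)C)/C=C(\C)C[C@H](O[Si](C)(C)C(C)(C)C)/C(=C\C=C(/C)CO[Si](C)(C)C(C)(C)C)C(C)=C | intermediate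
26 | (9R,10R,14S)-5-hydroxy-6-(phenylsulfonyl)-9,10,14-tris(tert-butyldimethylsilyloxy)-5,6-secocembra-1Z,3E,7E,11E,15-pentaene | O=S(=O)(c1ccccc1)C/C=C(\C)[C@@H](O[Si](C)(C)C(C)(C)C)[C@H](O[Si](C)(C)C(C)(C)C)/C=C(\C)C[C@H](O[Si](C)(C)C(C)(C)C)/C(=C\C=C(/C)CO)C(C)=C | intermediate
27 | (9R,10R,14S)-5-chloro-6-(phenylsulfonyl)-9,10,14-tris(tert-butyldimethylsilyloxy)-5,6-secocembra-1Z,3E,7E,11E,15-pentaene | O=S(=O)(c1ccccc1)C/C=C(\C)[C@@H](O[Si](C)(C)C(C)(C)C)[C@H](O[Si](C)(C)C(C)(C)C)/C=C(\C)C[C@H](O[Si](C)(C)C(C)(C)C)/C(=C\C=C(/C)CCl)C(C)=C | intermediate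
28 | potassium salt of the C6 carbanion of 27 | [K+].O=S(=O)(c1ccccc1)[CH-]/C=C(\C)[C@@H](O[Si](C)(C)C(C)(C)C)[C@H](O[Si](C)(C)C(C)(C)C)/C=C(\C)C[C@H](O[Si](C)(C)C(C)(C)C)/C(=C\C=C(/C)CCl)C(C)=C | intermediate
29 | (9R,10R,14S)-6-(phenylsulfonyl)-9,10,14-tris(tert-butyldimethylsilyloxy)cembra-1Z,3E,7E,11E,15-pentaene (C6 epimers) | C=C(C)/C1=C/C=C(\C)CC(S(=O)(=O)c2ccccc2)/C=C(\C)[C@@H](O[Si](C)(C)C(C)(C)C)[C@H](O[Si](C)(C)C(C)(C)C)/C=C(\C)C[C@@H]1O[Si](C)(C)C(C)(C)C | intermediate
30 | (9R,10R,14S)-9,10,14-tris(tert-butyldimethylsilyloxy)cembra-1Z,3E,7E,11E,15-pentaene | C=C(C)/C1=C/C=C(\C)CC/C=C(\C)[C@@H](O[Si](C)(C)C(C)(C)C)[C@H](O[Si](C)(C)C(C)(C)C)/C=C(\C)C[C@@H]1O[Si](C)(C)C(C)(C)C | intermediate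
31 | (9R,10R,14S)-cembra-1Z,3E,7E,11E,15-pentaene-9,10,14-triol | C=C(C)/C1=C/C=C(\C)CC/C=C(\C)[C@@H](O)[C@H](O)/C=C(\C)C[C@@H]1O | intermediate
32 | 9,10-O-phenylboronate of 31 | C=C(C)/C1=C/C=C(\C)CC/C=C(\C)[C@H]2OB(c3ccccc3)O[C@@H]2/C=C(\C)C[C@@H]1O | intermediate
33 | 14-O-acetyl-9,10-O-phenylboronate of 31 | C=C(C)/C1=C/C=C(\C)CC/C=C(\C)[C@H]2OB(c3ccccc3)O[C@@H]2/C=C(\C)C[C@@H]1OC(C)=O | intermediate
34 | (1Z,3E,7E,11E,9R,10R,14S)-14-acetoxycembra-1,3,7,11,15-pentaene-9,10-diol (CNP0330994.1) | C=C(C)/C1=C/C=C(\C)CC/C=C(\C)[C@@H](O)[C@H](O)/C=C(\C)C[C@@H]1OC(C)=O | target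

Total step count: 20.
Longest linear sequence: 14 steps (steps 7–20 from prop-2-yn-1-ol; steps 1–6 followed by 13–20 are equally long).

Steps most likely to fail

1. Step 17 (ring closure).
- What may go wrong: intermolecular alkylation may outrun ring closure. The base may strip HCl from the dienylic chloride, or the anion may expel the C9 silyloxide in a vinylogous elimination.
- Fallback, from 26 back to 29: 26 is treated with LiN(SiMe3)2 and methyl chloroformate. This carbonates the C5 alkoxide and acylates the C6 carbanion in one operation, giving the carbonate α-sulfonyl ester F1.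
- Under neutral Tsuji–Trost conditions (Pd(PPh3)4, THF, reflux, slow addition), zerovalent palladium ionises the C5 carbonate. The released methoxide deprotonates the now soft sulfonyl ester, and attack at the primary terminus C5 closes the same C5–C6 bond to the macrocyclic sulfonyl ester F2.
- Krapcho demethoxycarbonylation (LiCl, wet DMSO, heat) then returns to the route at 29.

2. Step 13 (fragment union).
- What may go wrong: the non-chelated Felkin–Anh pathway may compete and give poor facial selectivity at C10. The aldehyde may epimerise at C9 or its alkene may move into conjugation before it is consumed.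
- Fallback, from 21 and 7 back to 24: a Nozaki–Hiyama–Kishi coupling (CrCl2, NiCl2 cat., DMSO, rt) tolerates the sulfone and should favour the 10-epimeric anti alcohol F3.
- The epimer mixture is oxidised with Dess–Martin periodinane to the α-silyloxy enone F4.
- A Felkin–Anh-controlled 1,2-reduction with the bulky hydride LiBH(s-Bu)3 (THF, −78 °C) delivers hydride anti to the C9–O bond, gives the 9,10-syn alcohol, and returns to the route at 24.

3. Step 10 (C14 stereocentre).
- What may go wrong: addition to the hindered α-branched dienal may be slow, with erosion of enantioselectivity by the uncatalysed background reaction and acid-promoted Z to E isomerisation of the enal.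
- Fallback, from 15 back to 18: a Barbier propargylation (propargyl bromide, Zn, THF/aq. NH4Cl) gives the racemic homopropargylic alcohol F5.
- A lipase-catalysed kinetic resolution (Burkholderia cepacia lipase, vinyl acetate, t-BuOMe) should acylate the R enantiomer to the (4R)-acetate F6 and leave the S alcohol, which is 18.

Further compounds
F1 | step 17 | (9R,10R,14S)-5-(methoxycarbonyloxy)-6-(methoxycarbonyl)-6-(phenylsulfonyl)-9,10,14-tris(tert-butyldimethylsilyloxy)-5,6-secocembra-1Z,3E,7E,11E,15-pentaene (C6 epimers) | COC(=O)C(S(=O)(=O)c1ccccc1)/C=C(\C)[C@@H](O[Si](C)(C)C(C)(C)C)[C@H](O[Si](C)(C)C(C)(C)C)/C=C(\C)C[C@H](O[Si](C)(C)C(C)(C)C)/C(=C\C=C(/C)COC(=O)OC)C(C)=C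
F2 | step 17 | (9R,10R,14S)-6-(methoxycarbonyl)-6-(phenylsulfonyl)-9,10,14-tris(tert-butyldimethylsilyloxy)cembra-1Z,3E,7E,11E,15-pentaene (C6 epimers) | C=C(C)/C1=C/C=C(\C)CC(C(=O)OC)(S(=O)(=O)c2ccccc2)/C=C(\C)[C@@H](O[Si](C)(C)C(C)(C)C)[C@H](O[Si](C)(C)C(C)(C)C)/C=C(\C)C[C@@H]1O[Si](C)(C)C(C)(C)C
F3 | step 13 | (9R,10S,14S)-10-epimer of 24 | O=S(=O)(c1ccccc1)C/C=C(\C)[C@@H](O[Si](C)(C)C(C)(C)C)[C@@H](O)/C=C(\C)C[C@H](O[Si](C)(C)C(C)(C)C)/C(=C\C=C(/C)CO[Si](C)(C)C(C)(C)C)C(C)=C
F4 | step 13 | (9R,14S)-10-oxo-6-(phenylsulfonyl)-5,9,14-tris(tert-butyldimethylsilyloxy)-5,6-secocembra-1Z,3E,7E,11E,15-pentaene | O=S(=O)(c1ccccc1)C/C=C(\C)[C@@H](O[Si](C)(C)C(C)(C)C)C(=O)/C=C(\C)C[C@H](O[Si](C)(C)C(C)(C)C)/C(=C\C=C(/C)CO[Si](C)(C)C(C)(C)C)C(C)=C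
F5 | step 10 | racemic (5Z,7E)-9-(tert-butyldimethylsilyloxy)-8-methyl-5-(prop-1-en-2-yl)nona-5,7-dien-1-yn-4-ol | C#CCC(O)/C(=C\C=C(/C)CO[Si](C)(C)C(C)(C)C)C(C)=C
F6 | step 10 | (4R,5Z,7E)-9-(tert-butyldimethylsilyloxy)-8-methyl-5-(prop-1-en-2-yl)nona-5,7-dien-1-yn-4-yl acetate | C#CC[C@@H](OC(C)=O)/C(=C\C=C(/C)CO[Si](C)(C)C(C)(C)C)C(C)=C
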